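Ring A (C1–C5, C10; labdane numbering) is cut at C1–C2 and C3–C4, so that C2–C3 is acrolein and ring B carries everything else. The key step exploits two features of ring A: its gem-dimethyl carbon C4 is the tertiary radical of an isopropenyl group on C5, and C1 is a neopentyl aldehyde on the quaternary C10. One iron-hydride radical–polar crossover annulation adds that radical to acrolein and closes the enolate onto the aldehyde, giving the trans-decalin. The precursor, a cyclohexanone with C9 side chain, C10 methyl/formyl and C5 isopropenyl, comes from (+)-verbenone by cuprate addition, alkylation and strain-driven cyclobutane opening.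

Key step: step 9

Remark: labdane numbering is used for all intermediates; C9, epimerisable next to the C8 ketone, is drawn in the equatorial configuration that base equilibration should favour once that ketone is free, and both chiral starting materials are taken as commercial and enantiopure.

Step 1
Reactants: 1 (R)-monomethyl 3-methylglutarate
Product: 3 (S)-4-methyltetrahydro-2H-pyran-2-one, via hydroxy acid 2 (not isolated)
Conditions: LiBH4, THF, 0 °C → rt; then 2 M HCl, rt
Reagents that add atoms: none
Why: The first equivalent of LiBH4 converts the acid into its inert lithium carboxylate, the ester is then reduced chemoselectively (borohydride ester reduction) and acid closes the δ-lactone, which exchanges the roles of the two glutarate arms without touching the methyl-bearing stereocentre.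

Step 2
Reactants: 3 (S)-4-methyltetrahydro-2H-pyran-2-one
Product: 5 methyl (R)-5-iodo-3-methylpentanoate, via silyl ester 4 (not isolated)
Conditions: Me3SiI, CH2Cl2, rt; then MeOH, rt
Reagents that add atoms: iodotrimethylsilane, C[Si](C)(C)I; methanol, CO
Why: Silylation of the lactone carbonyl and SN2 attack of iodide at the primary O-alkyl carbon open the ring (silyl iodide lactone cleavage) and methanolysis of the silyl ester in the acidic medium should give the methyl ester, the stereocentre not being involved (only its descriptor changes).

Step 3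
Reactants: 6 (1R,5R)-(+)-verbenone; 7 vinylmagnesium bromide
Product: 8 (1R,4S,5S)-4,6,6-trimethyl-4-vinylbicyclo[3.1.1]heptan-2-one
Conditions: CH2=CHMgBr, CuI (10 mol%), THF, −40 °C → 0 °C; aq. NH4Cl
Reagents that add atoms: vinylmagnesium bromide 7, C=C[Mg]Br
Why: Copper-catalysed conjugate addition to the β,β-disubstituted enone creates the quaternary carbon that becomes C10, the vinyl group (a masked C1 formyl group) entering anti to the gem-dimethyl bridge so that the methyl group ends up cis to the carbon that becomes C4.

Step 4
Reactants: 8 the vinyl ketone; 5 methyl (R)-5-iodo-3-methylpentanoate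
Product: 9 methyl (3S)-3-methyl-5-[(1R,3S,4S,5S)-4,6,6-trimethyl-2-oxo-4-vinylbicyclo[3.1.1]heptan-3-yl]pentanoate
Conditions: LiN(i-Pr)2, THF, −78 °C; then 5, DMPU, −78 °C → 0 °C
Reagents that add atoms: iodide 5, ICC[C@H](C)CC(=O)OC
Why: Only one α-carbon can enolise (the other is a bridgehead) and the lithium enolate should be alkylated by the primary iodide from the face opposite the gem-dimethyl bridge (enolate SN2 alkylation), a provisional configuration at the later C9 that is corrected by equilibration in steps 7 and 10.

Step 5
Reactants: 9 the alkylated vinyl ketone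
Product: 11 hydroxymethyl ketone, via keto aldehyde 10 (not isolated)
Conditions: O3, CH2Cl2/MeOH, −78 °C; Me2S, −78 °C → rt; then NaBH4, −78 → −40 °C
Reagents that add atoms: ozone, [O-][O+]=O
Why: Ozonolysis cleaves the only C=C bond to the neopentyl aldehyde, which borohydride should reduce at low temperature in preference to the hindered ring ketone (chemoselective aldehyde reduction), so that C1 passes the cationic ring opening at the alcohol level.

Step 6
Reactants: 11 the hydroxymethyl ketone
Product: 12 methyl (3S)-5-[(1S,5S,6S)-2-acetoxy-6-(acetoxymethyl)-6-methyl-5-(prop-1-en-2-yl)cyclohex-2-en-1-yl]-3-methylpentanoate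
Conditions: Ac2O, Zn(OAc)2, BF3·OEt2, 0 °C → rt
Reagents that add atoms: acetic anhydride, CC(=O)OC(C)=O
Why: Lewis acid activation of the ketone cleaves the strained cyclobutane bond between the carbonyl α-carbon and the gem-dimethyl carbon (known nopinone ring opening), the enol being trapped as its acetate and the tertiary cation losing a methyl proton to give the C5 isopropenyl group, while the primary alcohol is acetylated at once and so cannot capture the cation.

Step 7
Reactants: 12 the enol acetate
Product: 13 methyl (3S)-5-[(1R,2S,3S)-2-(hydroxymethyl)-2-methyl-6-oxo-3-(prop-1-en-2-yl)cyclohexyl]-3-methylpentanoate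
Conditions: K2CO3, MeOH, rt
Reagents that add atoms: none
Why: Methanolysis removes the enol and primary acetates (transesterification) and the carbonate should equilibrate C9 next to the freed C8 ketone towards the epimer with the side chain equatorial and cis to the isopropenyl group.

Step 8
Reactants: 13 the hydroxy ketone
Product: 14 methyl (3S)-5-[(1R,2S,3S)-2-formyl-2-methyl-6-oxo-3-(prop-1-en-2-yl)cyclohexyl]-3-methylpentanoate
Conditions: Dess–Martin periodinane, NaHCO3, CH2Cl2, 0 °C → rt
Reagents that add atoms: none
Why: Dess–Martin oxidation converts the neopentyl primary alcohol into the non-enolisable C1 aldehyde under buffered conditions that leave the ketone, the alkene and C9 untouched.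

Step 9
Reactants: 14 the keto aldehyde; 15 acrolein
Product: 16 methyl (13S)-2-formyl-1-hydroxy-8-oxo-17-norlabdan-15-oate (diastereomer mixture at C1 and C2)
Conditions: Fe(acac)3 (30 mol%), PhSiH3, acrolein (3 equiv, slow addition), EtOH/(CH2OH)2, 0 °C → rt
Reagents that add atoms: acrolein 15, C=CC=O
Why: Hydrogen-atom transfer from an iron hydride (from Fe(acac)3 and PhSiH3) to the terminal carbon of the isopropenyl group gives the tertiary C4 radical, which adds to the β-carbon of acrolein (C3–C4 bond); the α-formyl radical is then reduced by divalent iron to an enolate that adds to the C1 aldehyde (C1–C2 bond). The closest known reaction type is the iron-hydride-initiated radical conjugate addition/aldol annulation of γ,δ-unsaturated aldehydes with enals and enones. Ring A closes in the aldol step by a 6-(enolexo)-exo-trig attack of the enolate carbon C2 on the aldehyde carbonyl. No lasting stereocentre is made, because C4 becomes an achiral gem-dimethyl carbon and the C1 carbinol and C2 formyl centres are erased in steps 10 and 11, while the trans ring fusion is dictated by the existing C5 and C10 configurations (isopropenyl and formyl trans-diequatorial on ring B). The step needs hydrogen-atom transfer only at the 1,1-disubstituted alkene and ring closure before the enolate is protonated; the first is secured because the isopropenyl group is the only alkene in 14, the second because the quaternary C10 holds the non-enolisable aldehyde within reach of a six-membered transition state, whereas the C8 ketone could only be reached through a seven-membered one.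

Step 10
Reactants: 16 the β-hydroxy aldehyde
Product: 18 methyl (13S)-2-formyl-8-oxo-17-norlabd-1-en-15-oate, via mesylate 17 (not isolated)
Conditions: MsCl, Et3N, CH2Cl2, 0 °C; then DBU, rt
Reagents that add atoms: none
Why: Mesylation and E1cB elimination should give the conjugated enal whatever the C1/C2 configuration, and DBU also equilibrates C9 of the trans-decalone to the equatorial 9β side chain.

Step 11
Reactants: 18 the enal
Product: 19 methyl (13S)-8-oxo-17-norlabd-1-en-15-oate
Conditions: RhCl(PPh3)3 (1.1 equiv), toluene, 110 °C
Reagents that add atoms: none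
Why: Tsuji–Wilkinson decarbonylation (formyl C–H oxidative addition to monovalent rhodium, CO extrusion, reductive elimination) replaces the formyl group by hydrogen, and any migration of the ring A double bond is harmless because that alkene is hydrogenated next.

Step 12
Reactants: 19 the ring A alkene
Product: 20 methyl (13S)-8-oxo-17-norlabdan-15-oate
Conditions: H2 (1 atm), Pd/C, EtOAc, rt
Reagents that add atoms: none
Why: Heterogeneous hydrogenation saturates the only C=C bond and leaves ketone and ester untouched, which completes the C1–C2 ethano unit of ring A.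

Step 13
Reactants: 20 the saturated C8 ketone
Product: 21 methyl (13S)-labd-8(17)-en-15-oate
Conditions: Ph3PCH3Br, KOtBu, THF, 0 °C → 50 °C
Reagents that add atoms: methyltriphenylphosphonium bromide, C[P+](c1ccccc1)(c1ccccc1)c1ccccc1.[Br-]
Why: Wittig methylenation with the unstabilised ylide should take the ketone much faster than the methyl ester, and the basic medium keeps C9 in its stable equatorial configuration before the ketone, and with it the epimerisability, disappears.

Step 14
Reactants: 21 the exocyclic alkene
Product: 22 methyl (13S)-7α-hydroxylabd-8(17)-en-15-oate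
Conditions: SeO2 (0.5 equiv), t-BuOOH, CH2Cl2, 0 °C → rt
Reagents that add atoms: tert-butyl hydroperoxide, CC(C)(C)OO (oxygen passed on through selenium dioxide, O=[Se]=O)
Why: Selenium dioxide allylic oxidation (ene reaction, then [2,3]-sigmatropic shift) should remove the axial 7α-hydrogen of the ring methylene in preference to the tertiary C9 hydrogen and deliver oxygen to the same α-face, giving the axial 7α-alcohol.

Step 15
Reactants: 22 the 7α-alcohol
Product: 23 methyl (13S)-7α-acetoxylabd-8(17)-en-15-oate (target)
Conditions: Ac2O, pyridine, DMAP (cat.), CH2Cl2, rt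
Reagents that add atoms: acetic anhydride, CC(=O)OC(C)=O
Why: DMAP-catalysed acylation of the secondary allylic alcohol proceeds with retention at C7 and should give the target acetate.

Compound list
1 | (R)-monomethyl 3-methylglutarate, (3R)-5-methoxy-3-methyl-5-oxopentanoic acid | C[C@H](CC(=O)O)CC(=O)OC | starting material
2 | (S)-5-hydroxy-3-methylpentanoic acid (lithium salt in the flask, not isolated) | C[C@H](CC(=O)O)CCO | intermediate
3 | (S)-4-methyltetrahydro-2H-pyran-2-one | C[C@@H]1CC(=O)OCC1 | intermediate
4 | trimethylsilyl (R)-5-iodo-3-methylpentanoate (not isolated) | ICC[C@H](C)CC(=O)O[Si](C)(C)C | intermediate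
5 | methyl (R)-5-iodo-3-methylpentanoate | ICC[C@H](C)CC(=O)OC | intermediate
6 | (1R,5R)-(+)-verbenone, (1R,5R)-4,6,6-trimethylbicyclo[3.1.1]hept-3-en-2-one | CC1=CC(=O)[C@@H]2C[C@H]1C2(C)C | starting material
7 | vinylmagnesium bromide | C=C[Mg]Br | starting material
8 | (1R,4S,5S)-4,6,6-trimethyl-4-vinylbicyclo[3.1.1]heptan-2-one (vinyl anti to the gem-dimethyl bridge) | C=C[C@]1(C)CC(=O)[C@@H]2C[C@H]1C2(C)C | intermediate
9 | methyl (3S)-3-methyl-5-[(1R,3S,4S,5S)-4,6,6-trimethyl-2-oxo-4-vinylbicyclo[3.1.1]heptan-3-yl]pentanoate (side chain and vinyl both anti to the gem-dimethyl bridge) | C=C[C@]1(C)[C@H](CC[C@H](C)CC(=O)OC)C(=O)[C@@H]2C[C@H]1C2(C)C | intermediate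
10 | methyl (3S)-5-[(1R,3S,4S,5S)-4-formyl-4,6,6-trimethyl-2-oxobicyclo[3.1.1]heptan-3-yl]-3-methylpentanoate (not isolated) | O=C[C@]1(C)[C@H](CC[C@H](C)CC(=O)OC)C(=O)[C@@H]2C[C@H]1C2(C)C | intermediate
11 | methyl (3S)-5-[(1R,3S,4S,5S)-4-(hydroxymethyl)-4,6,6-trimethyl-2-oxobicyclo[3.1.1]heptan-3-yl]-3-methylpentanoate | OC[C@]1(C)[C@H](CC[C@H](C)CC(=O)OC)C(=O)[C@@H]2C[C@H]1C2(C)C | intermediate
12 | methyl (3S)-5-[(1S,5S,6S)-2-acetoxy-6-(acetoxymethyl)-6-methyl-5-(prop-1-en-2-yl)cyclohex-2-en-1-yl]-3-methylpentanoate (ring B enol acetate C7=C8, side chain still 9α) | CC(=O)OC1=CC[C@@H](C(C)=C)[C@](C)(COC(C)=O)[C@@H]1CC[C@H](C)CC(=O)OC | intermediate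
13 | methyl (3S)-5-[(1R,2S,3S)-2-(hydroxymethyl)-2-methyl-6-oxo-3-(prop-1-en-2-yl)cyclohexyl]-3-methylpentanoate (9β side chain, 10β-methyl, 5β-isopropenyl) | O=C1CC[C@@H](C(C)=C)[C@](C)(CO)[C@H]1CC[C@H](C)CC(=O)OC | intermediate
14 | methyl (3S)-5-[(1R,2S,3S)-2-formyl-2-methyl-6-oxo-3-(prop-1-en-2-yl)cyclohexyl]-3-methylpentanoate | O=C1CC[C@@H](C(C)=C)[C@](C)(C=O)[C@H]1CC[C@H](C)CC(=O)OC | intermediate
15 | acrolein | C=CC=O | starting material
16 | methyl (13S)-2-formyl-1-hydroxy-8-oxo-17-norlabdan-15-oate (5α-H, 9α-H, 10β-methyl; mixture at C1 and C2) | O=C1CC[C@H]2C(C)(C)CC(C=O)C(O)[C@]2(C)[C@H]1CC[C@H](C)CC(=O)OC | intermediate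
17 | 1-O-methanesulfonate of 16 (not isolated) | O=C1CC[C@H]2C(C)(C)CC(C=O)C(OS(C)(=O)=O)[C@]2(C)[C@H]1CC[C@H](C)CC(=O)OC | intermediate
18 | methyl (13S)-2-formyl-8-oxo-17-norlabd-1-en-15-oate | O=C1CC[C@H]2C(C)(C)CC(C=O)=C[C@]2(C)[C@H]1CC[C@H](C)CC(=O)OC | intermediate
19 | methyl (13S)-8-oxo-17-norlabd-1-en-15-oate | O=C1CC[C@H]2C(C)(C)CC=C[C@]2(C)[C@H]1CC[C@H](C)CC(=O)OC | intermediate
20 | methyl (13S)-8-oxo-17-norlabdan-15-oate | O=C1CC[C@H]2C(C)(C)CCC[C@]2(C)[C@H]1CC[C@H](C)CC(=O)OC | intermediate
21 | methyl (13S)-labd-8(17)-en-15-oate | C=C1CC[C@H]2C(C)(C)CCC[C@]2(C)[C@H]1CC[C@H](C)CC(=O)OC | intermediate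
22 | methyl (13S)-7α-hydroxylabd-8(17)-en-15-oate | C=C1[C@H](O)C[C@H]2C(C)(C)CCC[C@]2(C)[C@H]1CC[C@H](C)CC(=O)OC | intermediate
23 | CNP0223602.1, methyl (13S)-7α-acetoxylabd-8(17)-en-15-oate, (5S,7R,9R,10S,13S) | C=C1[C@H](OC(C)=O)C[C@H]2C(C)(C)CCC[C@]2(C)[C@H]1CC[C@H](C)CC(=O)OC | target

Total step count: 15. Longest linear sequence: 14 steps (steps 1, 2 and 4 to 15).

Steps most likely to fail

Step 9. The acrolein-derived enolate may be protonated by the alcohol medium before it reaches the hindered neopentyl aldehyde, so that reductive coupling stops at the open chain. The fallback sets out from 14 and makes this outcome the aim. The same iron hydride coupling with acrolein is run under fully protic conditions (Fe(acac)3, PhSiH3, EtOH/(CH2OH)2, 60 °C) and should give the keto dialdehyde F1. Ring A is then closed in a separate amine-catalysed intramolecular aldol condensation (piperidinium acetate, toluene, 80 °C), in which only the new chain aldehyde can form an enamine and the C1 aldehyde is the only acceptor in six-membered reach. Dehydration gives the enal, and the route is rejoined at 18.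

Step 6. The tertiary cation released on cyclobutane cleavage may be captured by acetate, may undergo hydride or methyl shifts, or may lose a ring proton instead of a methyl proton. The fallback sets out from 11 and separates capture from elimination. Acetylation (Ac2O, pyridine) gives the keto acetate F2. Opening with Me3SiI (from Me3SiCl and NaI, MeCN, 0 °C), in which iodide captures the developing cation as the bond breaks, should give after aqueous work-up the tertiary iodide F3. Bimolecular elimination with DBU (toluene, 60 °C) towards the methyl hydrogens gives the isopropenyl keto acetate F4, and K2CO3 in MeOH returns to the route at 13.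

Step 4. C-alkylation of the hindered enolate next to the quaternary carbon by an unactivated iodide may be slow, so that proton transfer to the ester and O-alkylation compete. The fallback sets out from 5 and 8 and replaces the alkylation by an aldol route. Kornblum oxidation of 5 (DMSO, NaHCO3, 100 °C) gives methyl (S)-3-methyl-5-oxopentanoate F5. Addition of the lithium enolate of 8 (LiN(i-Pr)2, THF, −78 °C) to F5 should give the β-hydroxy ketone F6, and dehydration (MsCl, Et3N; then DBU) gives the alkylidene ketone F7. Conjugate reduction with [(Ph3P)CuH]6 (benzene, rt), which leaves the isolated vinyl group alone, returns to the route at 9, as an epimer mixture at the later C9 that steps 7 and 10 equilibrate.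

Further compounds
F1 | step 9 | keto dialdehyde, 14 with the isopropenyl group converted into a 2-methyl-5-oxopentan-2-yl group | O=C1CC[C@@H](C(C)(C)CCC=O)[C@](C)(C=O)[C@H]1CC[C@H](C)CC(=O)OC
F2 | step 6 | O-acetate of 11 | CC(=O)OC[C@]1(C)[C@H](CC[C@H](C)CC(=O)OC)C(=O)[C@@H]2C[C@H]1C2(C)C
F3 | step 6 | ring-opened keto acetate with a 2-iodopropan-2-yl group on C5 (side chain still 9α) | O=C1CC[C@@H](C(C)(C)I)[C@](C)(COC(C)=O)[C@@H]1CC[C@H](C)CC(=O)OC
F4 | step 6 | O-acetate of 13 (isopropenyl keto acetate, 9β side chain) | O=C1CC[C@@H](C(C)=C)[C@](C)(COC(C)=O)[C@H]1CC[C@H](C)CC(=O)OC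
F5 | step 4 | methyl (S)-3-methyl-5-oxopentanoate | O=CC[C@H](C)CC(=O)OC
F6 | step 4 | aldol adduct of 8 and F5 (β-hydroxy ketone, new centres as a mixture) | C=C[C@]1(C)C(C(O)C[C@H](C)CC(=O)OC)C(=O)[C@@H]2C[C@H]1C2(C)C
F7 | step 4 | alkylidene ketone from dehydration of F6 (alkene geometry not defined) | C=C[C@]1(C)C(=CC[C@H](C)CC(=O)OC)C(=O)[C@@H]2C[C@H]1C2(C)C
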